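**Early stop.** The quick number starts from the early times, so the runs come first.

in all of them: starting material 0.45 M
- noon: free catalyst 0.45 mM; run made earlier
- midnight: free catalyst 0.68 mM; run made earlier
- flask: free catalyst 0.90 mM; time 10 h

| run | time / h | target / % | isomer of the product / % | starting material / % |
|---|---|---|---|---|
| noon | 0.667 | 5.6 | 17.1 | 4.3 |
| noon | 1.33 | 6.7 | 16.5 | 3.4 |
| noon | 2.50 | 5.8 | 13.7 | 3.1 |
| noon | 4.00 | 5.5 | 11.1 | 2.0 |
| noon | 8.00 | 5.1 | 7.2 | 1.7 |
| midnight | 0.667 | 7.0 | 16.5 | 3.1 |
| midnight | 1.33 | 7.2 | 15.8 | 2.9 |
| midnight | 2.50 | 6.9 | 14.1 | 2.9 |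
| midnight | 4.00 | 7.2 | 11.8 | 2.4 |
| midnight | 8.00 | 6.7 | 7.8 | 1.6 |

(each reading ± 0.5 percentage points)



- share of target in target plus isomer of the product at 30 s
- share of target in target plus isomer of the product at 15 min
- share of target in target plus isomer of the product at 10 h
- which of target and isomer of the product there is more of at 10 h

By the first reading at 0.667 h, target already stands near the level it keeps in both runs. It averages 5.74 % in the noon run and 7.00 % in the midnight run.

**Target level.** These averages make target grow as the free catalyst charged to the power 0.481, so the new flask, with 0.90 mM, should hold 8.01 %.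

**Isomer drain.** Averaged over both runs, the isomer of the product falls from 16.1 % at 1.33 h to 7.50 % at 8.00 h. Taken as first order, c(isomer of the product) falls to half in each 6.03 h, the drain half-life.

**The number.** Assuming that the new flask holds at 8.00 h the 7.50 % of isomer averaged from the two runs, the drain half-life gives 5.96 % at 10 h, less than the 8.01 % of target. So the share c(target)/(c(target)+c(isomer of the product)), the selectivity of this pair, comes to 57.3 %, with target ahead. The times 30 s and 15 min lie before the first reading, so this reckoning commits to no share there.

**Forecast.** The hunch sent along, the forecast, gives 34 %, 31 % and 56 % with target ahead, holding of target that “it isn't fed by the isomer's decay”.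

**Result.** The flask gives 49.1 %, 35.3 % and 55.2 %, with target ahead, 8.18 % against 6.64 %.

    starting material + free catalyst ⇌ target + free catalyst, rate k1*[starting material]*[free catalyst] forward; the back reaction follows from the equilibrium constant (K = 0.590, k = 2.60 M⁻¹ s⁻¹)
    2 starting material → self-condensation product (k = 0.0100 M⁻¹ s⁻¹)
    starting material ⇌ isomer of the product (K = 4.50, k = 9.10 × 10⁻⁴ s⁻¹)
    free catalyst → spent catalyst (k = 0.00350 s⁻¹)
    starting material + free catalyst ⇌ idle complex, settled at all times (K = 4.00 M⁻¹)

**Drain used.** Target and isomer of the product stand level in the flask at 7.37 h, both at 8.18 %. Stepped on from that point with the drain half-life of 6.03 h, the reckoning gives 6.05 % of isomer at 10 h, and the flask holds 6.64 %. For the neighbour charged with 0.0036 M of free catalyst, the same step from 7.50 % gives 5.96 %, and that neighbour holds 6.98 %.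

The data are simulated with made-up constants; scatter was added.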